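(All constants are those of an exercise; the rest is arithmetic.)

The four set-ups below are neighbours on one bench, and each takes the same charge.

    starting material + reagent → single product + released group (k1 = 340 L mol⁻¹ h⁻¹)
    reagent + single product → bis adduct + released group (k2 = 340 L mol⁻¹ h⁻¹)
    reagent + bis adduct → triple product + released group (k3 = 160 L mol⁻¹ h⁻¹)
    reagent + single product → over-reaction product (k4 = 5.9 L mol⁻¹ h⁻¹)
    starting material + single product → side product (k5 = 28 L mol⁻¹ h⁻¹)

the same everywhere: reagent 0.0143 M

|  | starting material | remark | time |
|---|---|---|---|
| ochre | 0.013 M | one stirred flow tank at steady state, fed with the mixture as stated, mean residence time 5.0 h |  |
| green | 0.013 M | one stirred flow tank at steady state, fed with the mixture as stated, mean residence time 25.0 h |  |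
| grey | 0.013 M (fed, over 5.00 h) | all but starting material at the start; starting material goes in evenly over 5.00 h, the run ends at 5.0 h | 5.0 h |
| red | 0.013 M | everything together in a closed stirred flask, run for 5.0 h | 5.0 h |

- the set-up with the highest share of single product in all that became single product or bis adduct or triple product or over-reaction product or side product, at the outlet or at the end ("none" if the first two lie within 2 percentage points) (ochre / green / grey / red / none)
- share of single product in all that became single product or bis adduct or triple product or over-reaction product or side product, at the outlet or at the end, ochre
- share of single product in all that became single product or bis adduct or triple product or over-reaction product or side product, at the outlet or at the end, green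
- share of single product in all that became single product or bis adduct or triple product or over-reaction product or side product, at the outlet or at the end, grey
- share of single product in all that became single product or bis adduct or triple product or over-reaction product or side product, at the outlet or at the end, red

- in percentages every species weighs as the starting material in it: one side product counts as two
- the stated concentrations are those of everything mixed, before any reaction; amounts are the same in each set-up
- the feed brings no volume worth counting
- run time (grey): 5.0 h

Start with ochre, the short tank. Call its steady concentrations a for starting material and b for reagent, and its mean residence time τ. Let p be the sum of the constants of the two reagent steps that consume single product, 346 L mol⁻¹ h⁻¹, and q the constant of the side step, 28 L mol⁻¹ h⁻¹.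

The tank balances then give a simple rule. For each single product leaving, L = τ(pb + 2qa) units have gone elsewhere, with side product counted double. The share is therefore 1/(1 + L).

You need a and b, so iterate. Take a trial pseudo-first-order number of 2 for the first step, which means b is 0.00118 M. Without the side step, a is 0.00433 M and single product is 0.00289 M. Put that single product back into the balance, and a drops to 0.00382 M.

This gives 3.10. That is the loss number, units lost per single product leaving. My share for ochre is 24.4%, with the reagent balance left unclosed.

Now turn the question round. For green to beat ochre, its L must fall below that value. With τ at 25.0 h, green's a must sit under 0.00222 M even with no reagent term, against 0.00382 M in ochre. I bet against that. Red and grey have no such balance, so my reckoning stops here.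

The forecast says red, with 25%, 13%, 15% and 29% for ochre, green, grey and red. Its tank figures, it says, "come from rough hand balances".

The simulation gives red, with 25.1%, 13.0%, 20.2% and 28.0% in the same order. The forecast's grey is 5.2 percentage points low.

Put ochre's result back in: L reads 2.99, and its starting material at 0.00421 M gives a side part of 1.18, leaving a reagent part of 1.81. In red, at charged concentrations, single product has a half-life of 0.14 h by the onward reagent step, shorter than the 1.9 h by the side step, yet in ochre the reagent part exceeds the side part by a factor of just 1.53. In green, L reads 6.71, higher than ochre's, at a share of 13.0%.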